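Product was the first item: the meeting asked how much of it each flask holds at 30 min, counted against that flask's own charge of solid substrate.

in all of them: gas 5.5 mM (held)

| charge | solid substrate | remark | time |
|---|---|---|---|
| violet | 0.0091 M | run made earlier |  |
| Friday's | 0.025 M |  | 30 min |
| Thursday's | 0.015 M |  | 30 min |
| Wednesday's | 0.080 M |  | 30 min |
| Saturday's | 0.050 M |  | 30 min |
| Sunday's | 0.030 M |  | 30 min |

violet run (percent of the solid substrate charged)

| time / min | product / % | solid substrate / % |
|---|---|---|
| 1.50 | 1.8 | 96.8 |
| 3.00 | 6.1 | 93.3 |
| 6.00 | 12.3 | 86.4 |
| 12.0 | 26.9 | 71.9 |
| 20.0 | 46.1 | 53.3 |

(scatter of a reading: 0.5 percentage points)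

- given per volume of solution although it is solid: solid substrate
- at the start none of the gas is in solution
- at the start none of the solid substrate is in solution
- what has only dissolved of solid substrate counts as not reacted

* the flasks put in order of amount of product, in percent of the solid substrate charged, best first, at 30 min (Friday's / Thursday's / Wednesday's / Saturday's / Sunday's)
* the amount of product, in percent of the solid substrate charged of the flask you put first, at 30 min
* the amount of product, in percent of the solid substrate charged of the flask you put last, at 30 min

I took the minutes and also spoke first, at the blackboard, proposing to turn the violet percentages back into concentrations. Between 6.00 min and 12.0 min that run added 0.221 mM min⁻¹ of product, and between 12.0 min and 20.0 min it added 0.218 mM min⁻¹, while the solid substrate fell from 86.4% to 53.3%. So, I argued, the rate in this violet run is zero order in the solid substrate remaining, and some concentration in the solution must be holding still while solid remains.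

From the readings at 3.00 min and 20.0 min I reckoned 0.214 mM min⁻¹, and this is the output, the concentration of product added each minute while solid remains. Starting from the last violet reading, it gives 6.34 mM by 30 min, less than the smallest charge among the flasks asked about, the 0.015 M of Thursday's. I therefore expected 42.3% for Thursday's and 7.92% for Wednesday's, which has the largest charge of them.

The author of the forecast agreed on the shape, holding that “the rate does not depend on how much solid is present”. The forecast put down Thursday's > Friday's > Sunday's > Saturday's > Wednesday's, with 42.6% first and 8% last, each a little above mine.

The flasks give Thursday's > Friday's > Sunday's > Saturday's > Wednesday's, with 41.9% for Thursday's and 7.86% for Wednesday's, so the forecast's order stands and both its figures fall within their margins.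

    gas ⇌ coupling partner, rate k1*(csat - [coupling partner]) (kL = 0.0210 s⁻¹)
    dissolved substrate + coupling partner → product (k = 7.90 M⁻¹ s⁻¹)
    solid substrate ⇌ dissolved substrate, rate k3*(cs3 - [dissolved substrate]) while solid is left; crystals form when [dissolved substrate] > cs3 (solubility = 1.50 mM, k = 0.00250 s⁻¹)

Thursday's holds 6.28 mM of product and Wednesday's 6.28 mM, against the 6.34 mM from the output. At 30.0 min their dissolved substrate stands at 0.0840 mM and 0.0840 mM, and in Thursday's it is a steady state, made and used up at a ratio of 1.00. Carried on from the last violet reading, the output gives Thursday's 70.8% at 50 min. That neighbouring flask holds 70.2% of product, with 29.2% of its charge still solid.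

The data are calculated for an exercise, and the scatter is random.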